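**Retrosynthetic overview**

1. The C8–CH2 bond of the C-geranyl group is made last. Target 11 is the rearrangement isomer of (2S)-5,7-bis(geranyloxy)-4'-hydroxyflavanone 8, in which the future C8 substituent is parked on O5 through a temporary O5–CH2 bond. A Eu(III)-catalysed Claisen–Cope relay O5 → C6 → C8 carries it to C8 and unveils the 5-OH.
2. Enabling feature: O5 on ring A lies peri to the C4 carbonyl of ring C, so O5 and the carbonyl oxygen form a six-membered Eu(III) chelate that activates this ether only. C8 is the para position of O5 (the other ortho position, C4a, is blocked), and the O7 ether has no such neighbour.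
3. C2 (S) is set by Rh-catalysed asymmetric 1,4-addition of 4-hydroxyphenylboronic acid (ring B) to 5,7-bis(geranyloxy)chromone 6.
4. Chromone 6 comes from 2,4,6-trihydroxyacetophenone by one double O-geranylation (both geranyl groups enter in the same step) and a DMF-DMA annulation.
5. Ring order: ring A is purchased; ring C is closed in step 2 as the pyranone and brought to the flavanone level in step 3, when ring B is attached; the key step closes no ring.

Key step: step 4

Remark (assumption): geranyl = (2E)-3,7-dimethylocta-2,6-dien-1-yl; the (S)-biaryl bisphosphine is assumed to give 2S, by analogy with (S)-biaryl bisphosphines giving (S)-adducts of cyclic enones, and the (R)-ligand is used if the sense proves opposite.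

**Route**

Step 1
Reactants: 1 2,4,6-trihydroxyacetophenone; 2 geranyl bromide (2.1 equiv)
Product: 4 1-[2-hydroxy-4,6-bis(geranyloxy)phenyl]ethanone, via mono-ether 3 (not isolated)
Conditions: K2CO3, acetone, reflux
Reagents that add atoms: none
Why: Williamson ether synthesis: the free para-OH is alkylated first (mono-ether 3), then one of the two equivalent ortho-OH groups, by SN2 at the primary allylic bromide with the E-alkene untouched, while the last OH is held in a hydrogen bond to the acetyl carbonyl and stays free; no stereocentre.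

Step 2
Reactants: 4 1-[2-hydroxy-4,6-bis(geranyloxy)phenyl]ethanone
Product: 6 5,7-bis(geranyloxy)-4H-chromen-4-one, via enaminone 5 (not isolated)
Conditions: DMF-DMA, PhMe, 95 °C; then AcOH, 60 °C
Reagents that add atoms: N,N-dimethylformamide dimethyl acetal (DMF-DMA), COC(OC)N(C)C
Why: Chromone synthesis via an enaminone: condensation of the methyl ketone with DMF-DMA gives enaminone 5, and in warm acetic acid the free ortho-OH adds 6-endo to the β-carbon with loss of dimethylamine, which closes ring C as the pyran-4-one; no stereocentre.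

Step 3
Reactants: 6 5,7-bis(geranyloxy)-4H-chromen-4-one; 7 4-hydroxyphenylboronic acid (3 equiv)
Product: 8 (2S)-5,7-bis(geranyloxy)-2-(4-hydroxyphenyl)chroman-4-one
Conditions: [RhCl(C2H4)2]2 (1.5 mol%), (S)-MeO-F12-BIPHEP (3.3 mol%), KOH (10 mol%), dioxane/H2O 10:1, 30 °C
Reagents that add atoms: none
Why: Rh(I)-catalysed asymmetric 1,4-addition of an arylboronic acid to a chromone (Hayashi–Miyaura reaction): the aryl–Rh species bearing the C2-symmetric bisphosphine adds to one enantioface of C2=C3 and hydrolysis of the Rh enolate releases the flavanone, so C2 is set as S by the ligand under near-neutral conditions that do not open ring C.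

Step 4
Reactants: 8 (2S)-5,7-bis(geranyloxy)-2-(4-hydroxyphenyl)chroman-4-one
Product: 11 (2S)-8-geranyl-7-(geranyloxy)-5-hydroxy-2-(4-hydroxyphenyl)chroman-4-one (CNP0103685.1), via ortho-dienone 9 (not isolated), via para-dienone 10 (not isolated)
Conditions: Eu(fod)3 (10 mol%), CHCl3, 65 °C, sealed tube
Reagents that add atoms: none
Why: Eu(III) binds the C4 carbonyl oxygen and O5 in a six-membered chelate that polarises only the O5–CH2 bond, so the O5 geranyl ether undergoes an aromatic Claisen [3,3] shift to C6 (ortho-dienone 9, allyl unit inverted) while the unchelated O7 ether is left alone; a Cope [3,3] shift across C6–C7=C8 then breaks the crowded C6–C(quaternary) bond and forms the C8–CH2 bond (para-dienone 10), and enolisation of the C5 carbonyl gives phenol 11 with the 5-OH unveiled. The closest known reaction type is the Eu(fod)3-catalysed tandem Claisen–Cope (para-Claisen) rearrangement of 5-O-prenyl flavanones to 8-prenyl flavanones. No ring is closed. No permanent stereocentre is created (the centres at C6 and the quaternary side-chain carbon of 9 and at C8 of 10 are transient), and C2 should not be touched under these neutral conditions; the E geometry of the new side chain is controlled by two chair-like transition states in which the allyl unit keeps the same face toward ring A and the homoprenyl chain stays pseudo-equatorial, so the double inversion returns the linear (E)-geranyl group. The step needs chemoselectivity between two identical geranyl ethers (secured by the peri C4=O chelate at O5), regioselectivity for C8 (secured because C4a is blocked, C8 is the only para position of O5, and the quaternary group wedged between O5 and the O7 ether at C6 favours the Cope shift over tautomerisation) and E/Z fidelity (chair over boat).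

**Compound list**

1 | 2,4,6-trihydroxyacetophenone | CC(=O)c1c(O)cc(O)cc1O | starting material
2 | geranyl bromide, (2E)-1-bromo-3,7-dimethylocta-2,6-diene | CC(C)=CCC/C(C)=C/CBr | starting material
3 | 1-[4-(geranyloxy)-2,6-dihydroxyphenyl]ethanone (mono-ether) | CC(=O)c1c(O)cc(OC/C=C(\C)CCC=C(C)C)cc1O | intermediate
4 | 1-[2-hydroxy-4,6-bis(geranyloxy)phenyl]ethanone | CC(=O)c1c(O)cc(OC/C=C(\C)CCC=C(C)C)cc1OC/C=C(\C)CCC=C(C)C | intermediate
5 | (2E)-3-(dimethylamino)-1-[2-hydroxy-4,6-bis(geranyloxy)phenyl]prop-2-en-1-one (enaminone) | CN(C)/C=C/C(=O)c1c(O)cc(OC/C=C(\C)CCC=C(C)C)cc1OC/C=C(\C)CCC=C(C)C | intermediate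
6 | 5,7-bis(geranyloxy)-4H-chromen-4-one | O=c1ccoc2cc(OC/C=C(\C)CCC=C(C)C)cc(OC/C=C(\C)CCC=C(C)C)c12 | intermediate
7 | 4-hydroxyphenylboronic acid | OB(O)c1ccc(O)cc1 | starting material
8 | (2S)-5,7-bis(geranyloxy)-2-(4-hydroxyphenyl)chroman-4-one | CC(C)=CCC/C(C)=C/COc1cc(OC/C=C(\C)CCC=C(C)C)c2c(c1)O[C@H](c1ccc(O)cc1)CC2=O | intermediate
9 | (2S)-6-(3,7-dimethylocta-1,6-dien-3-yl)-7-(geranyloxy)-2-(4-hydroxyphenyl)-2,3-dihydro-4H-chromene-4,5(6H)-dione (ortho-dienone; mixture at C6 and the quaternary carbon) | O=C1C[C@@H](c2ccc(O)cc2)OC2=C1C(=O)C(C(C)(C=C)CCC=C(C)C)C(OC/C=C(\C)CCC=C(C)C)=C2 | intermediate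
10 | (2S)-8-geranyl-7-(geranyloxy)-2-(4-hydroxyphenyl)-2,3-dihydro-4H-chromene-4,5(8H)-dione (para-dienone; mixture at C8) | O=C1C[C@@H](c2ccc(O)cc2)OC2=C1C(=O)C=C(OC/C=C(\C)CCC=C(C)C)C2C/C=C(\C)CCC=C(C)C | intermediate
11 | (2S)-8-geranyl-7-(geranyloxy)-5-hydroxy-2-(4-hydroxyphenyl)chroman-4-one (CNP0103685.1) | CC(C)=CCC/C(C)=C/COc1cc(O)c2c(c1C/C=C(\C)CCC=C(C)C)O[C@H](c1ccc(O)cc1)CC2=O | target

**Step count and risks**

Total step count: 4. Longest linear sequence: 4 steps (1 → 4 → 6 → 8 → 11).

Steps most likely to fail:

1. Step 4 (key step). What may go wrong: leakage of one of the two [3,3] shifts through a boat transition state, which would turn the side chain into the Z isomer; tautomerisation of dienone 9 before the Cope shift, which would stop the relay at C6 with the branched side chain; slow competing rearrangement of the O7 ether; loss of catalyst activity through binding to the free 4'-OH. Fallback (intermolecular C-alkylation in place of the relay, from 1 back to 11): 1 is C-alkylated with geranyl bromide 2 (DBU, THF) at one of its two equivalent ring positions to give 1-(3-geranyl-2,4,6-trihydroxyphenyl)ethanone F1, in which the alkene geometry comes unchanged from the bromide. Selective O-alkylation of the unchelated para-OH with 2 (K2CO3, acetone) gives 1-[3-geranyl-4-(geranyloxy)-2,6-dihydroxyphenyl]ethanone F2. MOMCl and i-Pr2NEt cap the less hindered ortho-OH to give 1-[3-geranyl-4-(geranyloxy)-2-hydroxy-6-(methoxymethoxy)phenyl]ethanone F3. DMF-DMA gives the enaminone F4, which cyclises under mild acid through the only free OH to 8-geranyl-7-(geranyloxy)-5-(methoxymethoxy)-4H-chromen-4-one F5. The Rh-catalysed asymmetric addition of 7 as in step 3 gives (2S)-8-geranyl-7-(geranyloxy)-2-(4-hydroxyphenyl)-5-(methoxymethoxy)chroman-4-one F6, and HCl in MeOH removes the MOM group to give 11.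

2. Step 3. What may go wrong: slow addition to the electron-rich, peri-substituted chromone, protodeboronation of the electron-rich boronic acid, 1,2-addition of the aryl–Rh species to the product ketone, or incomplete enantioface control. Fallback (ring closure of a chalcone and resolution, from 4 back to 8): Claisen–Schmidt condensation of 4 with 4-hydroxybenzaldehyde (KOH, EtOH) gives (2E)-1-[2-hydroxy-4,6-bis(geranyloxy)phenyl]-3-(4-hydroxyphenyl)prop-2-en-1-one F7. Oxa-Michael cyclisation (NaOAc, EtOH, reflux) gives racemic 5,7-bis(geranyloxy)-2-(4-hydroxyphenyl)chroman-4-one F8. Preparative HPLC on a polysaccharide chiral phase delivers 8; the unwanted enantiomer can be re-equilibrated through F7 with base and recycled.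

3. Step 1. What may go wrong: C-alkylation of the ambident phloroglucinol phenoxide and over- or under-alkylation. Fallback (from 1 back to 4): Mitsunobu etherification of 1 with geraniol (2 equiv, PPh3, DIAD, THF, 0 °C), which activates the alcohol in place of the phenoxide and should favour O-alkylation of the two more acidic OH groups; no new compound is made.

**Further compounds**

F1 | step 4 | 1-(3-geranyl-2,4,6-trihydroxyphenyl)ethanone | CC(=O)c1c(O)cc(O)c(C/C=C(\C)CCC=C(C)C)c1O
F2 | step 4 | 1-[3-geranyl-4-(geranyloxy)-2,6-dihydroxyphenyl]ethanone | CC(=O)c1c(O)cc(OC/C=C(\C)CCC=C(C)C)c(C/C=C(\C)CCC=C(C)C)c1O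
F3 | step 4 | 1-[3-geranyl-4-(geranyloxy)-2-hydroxy-6-(methoxymethoxy)phenyl]ethanone | CC(=O)c1c(OCOC)cc(OC/C=C(\C)CCC=C(C)C)c(C/C=C(\C)CCC=C(C)C)c1O
F4 | step 4 | (2E)-3-(dimethylamino)-1-[3-geranyl-4-(geranyloxy)-2-hydroxy-6-(methoxymethoxy)phenyl]prop-2-en-1-one | CN(C)/C=C/C(=O)c1c(OCOC)cc(OC/C=C(\C)CCC=C(C)C)c(C/C=C(\C)CCC=C(C)C)c1O
F5 | step 4 | 8-geranyl-7-(geranyloxy)-5-(methoxymethoxy)-4H-chromen-4-one | O=c1ccoc2c(C/C=C(\C)CCC=C(C)C)c(OC/C=C(\C)CCC=C(C)C)cc(OCOC)c12
F6 | step 4 | (2S)-8-geranyl-7-(geranyloxy)-2-(4-hydroxyphenyl)-5-(methoxymethoxy)chroman-4-one | CC(C)=CCC/C(C)=C/COc1cc(OCOC)c2c(c1C/C=C(\C)CCC=C(C)C)O[C@H](c1ccc(O)cc1)CC2=O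
F7 | step 3 | (2E)-1-[2-hydroxy-4,6-bis(geranyloxy)phenyl]-3-(4-hydroxyphenyl)prop-2-en-1-one | O=C(/C=C/c1ccc(O)cc1)c1c(O)cc(OC/C=C(\C)CCC=C(C)C)cc1OC/C=C(\C)CCC=C(C)C
F8 | step 3 | racemic 5,7-bis(geranyloxy)-2-(4-hydroxyphenyl)chroman-4-one | CC(C)=CCC/C(C)=C/COc1cc(OC/C=C(\C)CCC=C(C)C)c2c(c1)OC(c1ccc(O)cc1)CC2=O
F0 | step 1 | none | none
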